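**Plan**

1. Target numbering, used throughout: bicyclo[3.2.1]octane with C1 (methyl bridgehead), C2–C3–C4 (enolised β-diketone bridge, acyl on C3), C5 (prenyl bridgehead), C6H2, C7 (CH with exo CMe2OH), C8 (bridging ketone).
2. Retrosynthesis cuts C3–acyl (C-acylation with (R)-2-methylbutanoic acid), then C2–C3 (Claisen closure of a C5 acetyl group onto the C1 ester), then C5–C4 (aldol, oxidation), then C1–C7 and C5–C6 of the cyclopentanone.
3. Enabling feature: C5–C8–C1, with C2 as the ester carbon, is the γ-carbon, ketone and α-carbon of a β-keto ester, and C6–C7–CMe2 is a 1,4-difunctionalised isoprene unit. The five-membered ring C1–C8–C5–C6–C7 is therefore the [3+2] sum of a keto ester dianion and an isoprene-derived bromo acetate.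
4. Forward: the cyclopentanone is made first in one flask (dianion alkylation C5–C6, then palladium allylic alkylation C1–C7). Hydration and silylation follow, C5 is acetylated, the six-membered ring C1–C2–C3–C4–C5–C8 is closed, C3 is acylated and the silyl group is removed.
5. Stereochemistry: C7 from the chiral palladium ligand; C1 relayed from C7 in the same ring closure; C5 by aldol attack anti to the C7 side chain, confirmed by the bridging that only the cis isomer can undergo; the side-chain centre from the (R)-acid.

Key step: step 4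

Remark: L* is N,N'-[(1R,2R)-cyclohexane-1,2-diyl]bis[2-(diphenylphosphanyl)benzamide]; that this ligand enantiomer gives the required C7 configuration is an assumption to be checked on the first run (the mirror-image ligand is the remedy), and the enolised triketones are drawn as their C2-enol tautomers.

**Route**

Step 1
Reactants: 1 isoprene (2-methylbuta-1,3-diene)
Product: 2 (E)-4-chloro-2-methylbut-2-en-1-yl acetate
Conditions: Pd(OAc)2 (5 mol %), LiCl, LiOAc, p-benzoquinone, AcOH–pentane, rt
Reagents that add atoms: lithium chloride, [Li+].[Cl-]; acetic acid, CC(=O)O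
Why: Palladium-catalysed oxidative 1,4-chloroacetoxylation of a 1,3-diene, in which acetate adds to the diene on divalent palladium at the CH2 of the methyl-bearing alkene, chloride attacks the unsubstituted terminus of the resulting π-allyl complex to give the E-alkene, and benzoquinone returns zerovalent palladium to the divalent state.

Step 2
Reactants: 2 (E)-4-chloro-2-methylbut-2-en-1-yl acetate
Product: 3 (E)-4-bromo-2-methylbut-2-en-1-yl acetate
Conditions: LiBr (excess), acetone, rt
Reagents that add atoms: lithium bromide, [Li+].[Br-]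
Why: Finkelstein halide exchange (SN2) at the primary allylic chloride, driven by the low solubility of LiCl in acetone, leaves the acetate untouched and provides the more reactive bromide needed for alkylation at −78 °C in step 4.

Step 3
Reactants: 4 methyl 2-methyl-3-oxobutanoate; 5 1-bromo-3-methylbut-2-ene (prenyl bromide)
Product: 6 methyl 2,7-dimethyl-3-oxooct-6-enoate
Conditions: NaH, THF, 0 °C; n-BuLi, 0 °C; 5, 0 °C to rt; aq. HCl
Reagents that add atoms: none
Why: γ-Alkylation of a β-keto ester dianion, in which the unstabilised γ-carbanion formed by the second deprotonation is the only site that reacts with the allylic bromide (SN2); the α-centre is labile and of no consequence.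

Step 4
Reactants: 6 methyl 2,7-dimethyl-3-oxooct-6-enoate; 3 (E)-4-bromo-2-methylbut-2-en-1-yl acetate
Product: 8 methyl (1R,3R,5R)-1-methyl-3-(3-methylbut-2-en-1-yl)-2-oxo-5-(prop-1-en-2-yl)cyclopentane-1-carboxylate, via sodium enolate of the γ-alkylated acetoxy keto ester 7 (not isolated)
Conditions: NaH, THF, 0 °C; n-BuLi, 0 °C; 3, −78 °C; then Pd2(dba)3·CHCl3 (2.5 mol %), L* (7.5 mol %), THF, −78 °C to rt
Reagents that add atoms: none
Why: The dianion of 6 attacks the primary allylic bromide of 3 through its more basic γ-carbon by SN2 at −78 °C, which forms C5–C6 and leaves the chelated α-enolate 7; zerovalent palladium then ionises the allylic acetate and the enolate carbon C1 attacks the internal terminus C7 of the 2-methylallyl complex anti to the metal, which forms C1–C7. The closest known reactions are the γ-alkylation of β-keto ester dianions and the intramolecular Tsuji–Trost alkylation of 8-acyloxy-3-oxooct-6-enoates to 2-alkoxycarbonyl-3-alkenylcyclopentanones, run here in sequence in one flask with a chiral diphosphine. The cyclopentanone closes in a 5-exo mode (enolexo through the ester enolate), and the remaining alkene becomes the exocyclic isopropenyl group. C7 is set by the ligand, because the two faces of the allyl complex interconvert through the η1 form at the unsubstituted CH2 terminus, so the chiral pocket can select one face from an achiral chain; C1 follows from the chelated Z-enolate, which holds the ester syn to the enolate oxygen while the methylallyl unit takes the outward position, cis to the C1 methyl and anti to the ester; C5 forms without control and stays epimerisable. The step needs γ- over α-alkylation (secured by the higher basicity of the γ-carbanion), bromide over acetate displacement (SN2 before the catalyst is added), C- over O-allylation (an O-allyl enol ether re-ionises under palladium) and five- over seven-membered closure (the syn allyl complex from the E-alkene cannot span a seven-membered ring without isomerising).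

Step 5
Reactants: 8 methyl (1R,3R,5R)-1-methyl-3-(3-methylbut-2-en-1-yl)-2-oxo-5-(prop-1-en-2-yl)cyclopentane-1-carboxylate
Product: 9 methyl (1R,3R,5S)-5-(2-hydroxypropan-2-yl)-1-methyl-3-(3-methylbut-2-en-1-yl)-2-oxocyclopentane-1-carboxylate
Conditions: Co(acac)2 (20 mol %), PhSiH3, O2 (1 atm), THF, rt
Reagents that add atoms: dioxygen, O=O
Why: Mukaiyama hydration (hydrogen-atom transfer from a cobalt hydride, trapping of the tertiary radical by O2 and reduction of the peroxide by the silane) gives the Markovnikov tertiary alcohol, and the 1,1-disubstituted isopropenyl group should react ahead of the more hindered trisubstituted prenyl alkene while ketone, ester, C1 and C7 are untouched.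

Step 6
Reactants: 9 methyl (1R,3R,5S)-5-(2-hydroxypropan-2-yl)-1-methyl-3-(3-methylbut-2-en-1-yl)-2-oxocyclopentane-1-carboxylate
Product: 10 methyl (1R,3R,5S)-1-methyl-3-(3-methylbut-2-en-1-yl)-2-oxo-5-[2-(triethylsilyloxy)propan-2-yl]cyclopentane-1-carboxylate
Conditions: Et3SiOTf, 2,6-lutidine, CH2Cl2, −78 to 0 °C
Reagents that add atoms: triethylsilyl trifluoromethanesulfonate, CC[Si](CC)(CC)OS(=O)(=O)C(F)(F)F
Why: Silylation of the hindered tertiary alcohol with a silyl triflate and a hindered pyridine base, which keeps the alkoxide from attacking the neighbouring C8 ketone (retro-Claisen ring opening) in the basic steps that follow.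

Step 7
Reactants: 10 methyl (1R,3R,5S)-1-methyl-3-(3-methylbut-2-en-1-yl)-2-oxo-5-[2-(triethylsilyloxy)propan-2-yl]cyclopentane-1-carboxylate; 11 acetaldehyde
Product: 12 methyl (1R,3R,5S)-3-(1-hydroxyethyl)-1-methyl-3-(3-methylbut-2-en-1-yl)-2-oxo-5-[2-(triethylsilyloxy)propan-2-yl]cyclopentane-1-carboxylate
Conditions: LiN(i-Pr)2, THF, −78 °C; 11, −78 °C; AcOH quench at −78 °C
Reagents that add atoms: none
Why: Directed aldol addition of the lithium enolate (C5 is the only enolisable position) through a Zimmerman–Traxler-type transition state, in which the aldehyde should approach planar C5 from the face opposite to the C7 silyloxyalkyl group and the C1 methyl group, i.e., cis to the C1 ester, which sets the C5 quaternary centre; the carbinol centre is removed in step 8.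

Step 8
Reactants: 12 methyl (1R,3R,5S)-3-(1-hydroxyethyl)-1-methyl-3-(3-methylbut-2-en-1-yl)-2-oxo-5-[2-(triethylsilyloxy)propan-2-yl]cyclopentane-1-carboxylate
Product: 13 methyl (1R,3R,5S)-3-acetyl-1-methyl-3-(3-methylbut-2-en-1-yl)-2-oxo-5-[2-(triethylsilyloxy)propan-2-yl]cyclopentane-1-carboxylate
Conditions: Dess–Martin periodinane, CH2Cl2, 0 °C to rt
Reagents that add atoms: none
Why: Dess–Martin oxidation of the secondary alcohol to the methyl ketone under near-neutral conditions, which avoids retro-aldol cleavage of the quaternary β-hydroxy ketone and touches no stereocentre of the ring.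

Step 9
Reactants: 13 methyl (1R,3R,5S)-3-acetyl-1-methyl-3-(3-methylbut-2-en-1-yl)-2-oxo-5-[2-(triethylsilyloxy)propan-2-yl]cyclopentane-1-carboxylate
Product: 14 (1S,5R,7S)-1-methyl-5-(3-methylbut-2-en-1-yl)-7-[2-(triethylsilyloxy)propan-2-yl]bicyclo[3.2.1]octane-2,4,8-trione
Conditions: LiN(SiMe3)2 (2.2 equiv), THF, −78 to 0 °C; cold 0.5 M HCl
Reagents that add atoms: none
Why: Intramolecular Claisen (Dieckmann-type) condensation in which the enolate of the acetyl methyl group, the only enolisable position, attacks the cis-disposed C1 ester in a 6-exo-trig closure of the C1–C2–C3–C4–C5–C8 ring, as in the known closure of cis-3-acetylcyclopentanecarboxylates to bicyclo[3.2.1]octane-2,4-diones, with deprotonation of the new β-diketone by the second equivalent of base as the driving force; only the C5 epimer with acetyl cis to the ester can close.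

Step 10
Reactants: 14 (1S,5R,7S)-1-methyl-5-(3-methylbut-2-en-1-yl)-7-[2-(triethylsilyloxy)propan-2-yl]bicyclo[3.2.1]octane-2,4,8-trione; 15 (R)-2-methylbutanoic acid
Product: 17 (1S,5S,7S)-2-hydroxy-1-methyl-3-[(2R)-2-methylbutanoyl]-5-(3-methylbut-2-en-1-yl)-7-[2-(triethylsilyloxy)propan-2-yl]bicyclo[3.2.1]oct-2-ene-4,8-dione, via enol ester 16 (not isolated)
Conditions: DCC, DMAP (1.2 equiv), CH2Cl2, 0 °C to rt, then 40 °C
Reagents that add atoms: none
Why: Steglich O-acylation of the enolised β-diketone followed by DMAP-mediated O-to-C acyl migration, the standard route to 2-acyl-1,3-diones, gives the C3-acylated triketone as the thermodynamic product, and the α-centre of the acid is carried through because the acyl group is activated without strong base.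

Step 11
Reactants: 17 (1S,5S,7S)-2-hydroxy-1-methyl-3-[(2R)-2-methylbutanoyl]-5-(3-methylbut-2-en-1-yl)-7-[2-(triethylsilyloxy)propan-2-yl]bicyclo[3.2.1]oct-2-ene-4,8-dione
Product: 18 (1S,5S,7S)-2-hydroxy-7-(2-hydroxypropan-2-yl)-1-methyl-3-[(2R)-2-methylbutanoyl]-5-(3-methylbut-2-en-1-yl)bicyclo[3.2.1]oct-2-ene-4,8-dione
Conditions: HF·pyridine, THF, 0 °C to rt
Reagents that add atoms: none
Why: Fluoride-mediated cleavage of the tertiary triethylsilyl ether under buffered conditions that should leave the enolised triketone, the prenyl alkene and all stereocentres intact.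

**Compound list**

1 | isoprene | C=CC(C)=C | starting material
2 | (E)-4-chloro-2-methylbut-2-en-1-yl acetate | CC(=O)OC/C(C)=C/CCl | intermediate
3 | (E)-4-bromo-2-methylbut-2-en-1-yl acetate | CC(=O)OC/C(C)=C/CBr | intermediate
4 | methyl 2-methyl-3-oxobutanoate (methyl 2-methylacetoacetate) | COC(=O)C(C)C(C)=O | starting material
5 | 1-bromo-3-methylbut-2-ene (prenyl bromide) | CC(C)=CCBr | starting material
6 | methyl 2,7-dimethyl-3-oxooct-6-enoate (racemic, labile centre) | COC(=O)C(C)C(=O)CCC=C(C)C | intermediate
7 | sodium enolate of methyl (6E)-8-acetoxy-2,7-dimethyl-4-(3-methylbut-2-en-1-yl)-3-oxooct-6-enoate (racemic at C4 of the chain) | COC(=O)C(C)=C([O-])C(CC=C(C)C)C/C=C(\C)COC(C)=O.[Na+] | intermediate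
8 | methyl (1R,3R,5R)-1-methyl-3-(3-methylbut-2-en-1-yl)-2-oxo-5-(prop-1-en-2-yl)cyclopentane-1-carboxylate (ring C3 epimerisable; 3,5-cis epimer drawn) | COC(=O)[C@@]1(C)C(=O)[C@H](CC=C(C)C)C[C@@H]1C(C)=C | intermediate
9 | methyl (1R,3R,5S)-5-(2-hydroxypropan-2-yl)-1-methyl-3-(3-methylbut-2-en-1-yl)-2-oxocyclopentane-1-carboxylate (ring C3 epimerisable) | COC(=O)[C@@]1(C)C(=O)[C@H](CC=C(C)C)C[C@@H]1C(C)(C)O | intermediate
10 | methyl (1R,3R,5S)-1-methyl-3-(3-methylbut-2-en-1-yl)-2-oxo-5-[2-(triethylsilyloxy)propan-2-yl]cyclopentane-1-carboxylate (ring C3 epimerisable) | COC(=O)[C@@]1(C)C(=O)[C@H](CC=C(C)C)C[C@@H]1C(C)(C)O[Si](CC)(CC)CC | intermediate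
11 | acetaldehyde | CC=O | starting material
12 | methyl (1R,3R,5S)-3-(1-hydroxyethyl)-1-methyl-3-(3-methylbut-2-en-1-yl)-2-oxo-5-[2-(triethylsilyloxy)propan-2-yl]cyclopentane-1-carboxylate (carbinol epimers) | COC(=O)[C@@]1(C)C(=O)[C@](C(C)O)(CC=C(C)C)C[C@@H]1C(C)(C)O[Si](CC)(CC)CC | intermediate
13 | methyl (1R,3R,5S)-3-acetyl-1-methyl-3-(3-methylbut-2-en-1-yl)-2-oxo-5-[2-(triethylsilyloxy)propan-2-yl]cyclopentane-1-carboxylate | COC(=O)[C@@]1(C)C(=O)[C@](C(C)=O)(CC=C(C)C)C[C@@H]1C(C)(C)O[Si](CC)(CC)CC | intermediate
14 | (1S,5R,7S)-1-methyl-5-(3-methylbut-2-en-1-yl)-7-[2-(triethylsilyloxy)propan-2-yl]bicyclo[3.2.1]octane-2,4,8-trione | O=C1CC(=O)[C@@]2(C)C(=O)[C@]1(CC=C(C)C)C[C@@H]2C(C)(C)O[Si](CC)(CC)CC | intermediate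
15 | (R)-2-methylbutanoic acid | CC[C@@H](C)C(=O)O | starting material
16 | (1S,5R,7S)-1-methyl-5-(3-methylbut-2-en-1-yl)-4,8-dioxo-7-[2-(triethylsilyloxy)propan-2-yl]bicyclo[3.2.1]oct-2-en-2-yl (2R)-2-methylbutanoate | CC[C@@H](C)C(=O)OC1=CC(=O)[C@@]2(CC=C(C)C)C[C@H](C(C)(C)O[Si](CC)(CC)CC)[C@]1(C)C2=O | intermediate
17 | (1S,5S,7S)-2-hydroxy-1-methyl-3-[(2R)-2-methylbutanoyl]-5-(3-methylbut-2-en-1-yl)-7-[2-(triethylsilyloxy)propan-2-yl]bicyclo[3.2.1]oct-2-ene-4,8-dione | CC[C@@H](C)C(=O)C1=C(O)[C@@]2(C)C(=O)[C@](CC=C(C)C)(C[C@@H]2C(C)(C)O[Si](CC)(CC)CC)C1=O | intermediate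
18 | (1S,5S,7S)-2-hydroxy-7-(2-hydroxypropan-2-yl)-1-methyl-3-[(2R)-2-methylbutanoyl]-5-(3-methylbut-2-en-1-yl)bicyclo[3.2.1]oct-2-ene-4,8-dione | CC[C@@H](C)C(=O)C1=C(O)[C@@]2(C)C(=O)[C@](CC=C(C)C)(C[C@@H]2C(C)(C)O)C1=O | target

**Step count and risks**

Total: 11 steps. Longest linear sequence: 10 steps (1 to 18 through steps 1, 2 and 4–11).

Step 4 is the most exposed. Stereocontrol in the palladium ring closure may erode. Enolate 7 is racemic at C5, so one enantiomer may be mismatched with the ligand, and the tight sodium ion pair with bromide and acetate salts may disturb face selection at C7 and the C1/C7 relationship. O-allylation or closure at the CH2 terminus would add to the loss. The fallback sets out from 4 and 3 and returns at 8. The dianion of 4 (NaH, then n-BuLi, THF) is alkylated with 3 at −78 °C and quenched, and methyl (E)-8-acetoxy-2,7-dimethyl-3-oxooct-6-enoate F1 is isolated; it carries no stereocentre in the tether. Purified F1 is cyclised under soft-enolisation Tsuji–Trost conditions (Pd2(dba)3·CHCl3, L*, tetramethylguanidine, toluene) to methyl (1R,5R)-1-methyl-2-oxo-5-(prop-1-en-2-yl)cyclopentane-1-carboxylate F2. The prenyl group is then introduced by alkylation of the lithium enolate of F2 (LiN(i-Pr)2, THF, −78 °C, then 5), which gives 8.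

Step 7 is next. Facial discrimination at C5 may be poor, because the groups that differentiate the two faces (the C7 side chain and the C1 substituents) are remote from the reacting carbon, and retro-aldol cleavage may occur on warming. The fallback sets out from 10 and returns at 14. Krapcho dealkoxycarbonylation (LiCl, wet DMSO, 150 °C) removes the C1 ester and gives (3S)-2-methyl-5-(3-methylbut-2-en-1-yl)-3-[2-(triethylsilyloxy)propan-2-yl]cyclopentan-1-one F3. Silylation (Me3SiOTf, Et3N, CH2Cl2) gives the trimethylsilyl enol ether (3S)-2-methyl-5-(3-methylbut-2-en-1-yl)-3-[2-(triethylsilyloxy)propan-2-yl]-1-(trimethylsilyloxy)cyclopent-1-ene F4. An Effenberger-type annulation with malonyl dichloride (Et2O, −20 °C, then aqueous KOH with BnEt3NCl) acylates C1 anti to the vicinal C7 substituent and closes onto C5 intramolecularly. The bridge is then cis by necessity and exo to the side chain, and the product is 14.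

Step 5 is the third. Hydrogen-atom transfer to the prenyl alkene may compete with the isopropenyl group and lead to over-hydration. The fallback sets out from 8 and returns at 9, and replaces the radical hydration by an ionic one whose preference for 1,1-disubstituted over trisubstituted alkenes is well established. Oxymercuration (Hg(OAc)2, THF–H2O, rt) gives methyl (1R,3R,5S)-5-[1-(acetoxymercurio)-2-hydroxypropan-2-yl]-1-methyl-3-(3-methylbut-2-en-1-yl)-2-oxocyclopentane-1-carboxylate F5. Reductive demercuration with excess NaBH4 in aqueous NaOH at 0 °C is expected to reduce the C8 ketone as well and gives methyl (1R,3R,5S)-2-hydroxy-5-(2-hydroxypropan-2-yl)-1-methyl-3-(3-methylbut-2-en-1-yl)cyclopentane-1-carboxylate F6. Dess–Martin oxidation of the secondary alcohol of F6 returns 9.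

**Further compounds**

F1 | step 4 | methyl (E)-8-acetoxy-2,7-dimethyl-3-oxooct-6-enoate | COC(=O)C(C)C(=O)CC/C=C(\C)COC(C)=O
F2 | step 4 | methyl (1R,5R)-1-methyl-2-oxo-5-(prop-1-en-2-yl)cyclopentane-1-carboxylate | COC(=O)[C@@]1(C)C(=O)CC[C@@H]1C(C)=C
F3 | step 7 | (3S)-2-methyl-5-(3-methylbut-2-en-1-yl)-3-[2-(triethylsilyloxy)propan-2-yl]cyclopentan-1-one (C2 and C5 epimers) | CC1C(=O)C(CC=C(C)C)C[C@@H]1C(C)(C)O[Si](CC)(CC)CC
F4 | step 7 | (3S)-2-methyl-5-(3-methylbut-2-en-1-yl)-3-[2-(triethylsilyloxy)propan-2-yl]-1-(trimethylsilyloxy)cyclopent-1-ene | CC1=C(O[Si](C)(C)C)C(CC=C(C)C)C[C@@H]1C(C)(C)O[Si](CC)(CC)CC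
F5 | step 5 | methyl (1R,3R,5S)-5-[1-(acetoxymercurio)-2-hydroxypropan-2-yl]-1-methyl-3-(3-methylbut-2-en-1-yl)-2-oxocyclopentane-1-carboxylate (carbinol epimers) | COC(=O)[C@@]1(C)C(=O)[C@H](CC=C(C)C)C[C@@H]1C(C)(O)C[Hg]OC(C)=O
F6 | step 5 | methyl (1R,3R,5S)-2-hydroxy-5-(2-hydroxypropan-2-yl)-1-methyl-3-(3-methylbut-2-en-1-yl)cyclopentane-1-carboxylate (C2 epimers) | COC(=O)[C@@]1(C)C(O)[C@H](CC=C(C)C)C[C@@H]1C(C)(C)O
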